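## The problem

The target is an azaphilone: a pyran (O2, C1, C3, C4, C4a, C8a; isochromene numbering throughout) fused along C4a–C8a to a cyclohexadienedione (C4a, C5, C6, C7, C8, C8a). C3 carries an (E)-3-acetoxyprop-1-enyl chain, and C7 carries a methyl group and an orsellinate ester. C7 is the only stereocentre, (S) as read from the SMILES. It is quaternary and lies between two carbonyl groups, so no other centre in the molecule can set it; at most it can bias a transient centre at C4a across the ring. Its absolute configuration therefore has to come from a reagent. Several groups will not survive rough treatment: the primary allylic acetate (alkoxides, hydrides), the pyranoquinone (amines and other nucleophiles at C1 and C3), the non-enolisable C6–C7–C8 diketone (retro-Claisen cleavage), and the free resorcinol (oxidants). The ester joins a tertiary alcohol to a 2,6-disubstituted benzoic acid, which makes ordinary acyl transfer very hard. The feature that opens the structure is that, once C1 is a formyl group on the carbocycle, O2=C1–C8a=C4a is a 1-oxadiene, and a two-carbon enol ether can add across O2 and C4a to supply C3 and C4 and close the pyran. If the carbocycle carries a second formyl group at C5, its two halves (C8a/C8 and C5/C6) differ only in where the enol proton sits, so the mirror-image forms interconvert by proton shift, and choosing which half reacts is the same as choosing the configuration at C7.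

## Retrosynthesis

**18 ⇐ 16.** No skeletal bond is cut. Methanol is added back across C3=C4 and the two phenols are masked as methoxymethyl ethers, giving the C3 methyl ketal 16 by way of the bis(methoxymethyl) ether 17. Both changes are undone by acid, so one final operation serves for both. The C3 methoxy group is kept this late on purpose (see 14 ⇐ 7 + 13). The forward step must leave the allylic acetate and the tertiary ester untouched.

**16 ⇐ 15 ⇐ 14.** The C4a=C5 double bond is traced back to an α-diazo ketone 15 (C5 diazo, C4a–H), and 15 to the α-formyl ketone 14, so the bond cut is C5–CHO. The neighbouring option, hydrolytic retro-Claisen deformylation followed by quinone dehydrogenation, needs a nucleophilic base that would attack the acetate and the C6–C7–C8 diketone. Deformylative diazo transfer needs only triethylamine, and the following hydride shift needs no oxidant. Precursor 14 regains the C5 formyl group that makes the two halves of the carbocycle equivalent before the key step. The forward steps must be fast and non-acidic, because 14 is configurationally secure only while its pyran stays closed.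

**14 ⇐ 7 + 13 (key disconnection).** The bonds O2–C3 and C4–C4a are cut, which opens the pyran and returns the diformyl quinol ester 7 and the 2-methoxydiene 13.
- Against its neighbours: the usual azaphilone assembly closes the pyran by oxygen attack on an alkyne and leaves C7 to a separate enantioselective oxidation. This cut instead puts ring formation and the choice of C7 configuration into one event.
- Simplification: all three stereocentres of 14 disappear. Compound 7 is a monocyclic racemate that equilibrates by itself, and 13 is a five-carbon diene.
- Asked of the forward reaction: it must select one of the two equivalent formyl-enone halves, and the pyran must not reopen while the second formyl group is present. A ring-opened species has two equivalent formyl-enol halves and can reclose on either, which gives the enantiomer. Methanol is therefore not eliminated at this stage, because elimination from a ketal whose ring oxygen is the better leaving group would pass through such open forms.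

**7 ⇐ 2 + 6.** The C7–O bond is cut. Forming it by oxidative dearomatisation with a carboxylate as the nucleophile (a trivalent-iodine dicarboxylate 6) avoids acylating a tertiary alcohol, next to an acidic enol, with a 2,6-disubstituted benzoyl electrophile. The precursor 2 is a flat, achiral phenol. The forward reaction must deliver the carboxylate to the methyl-bearing carbon between the two hydroxyl groups; stereocontrol is not needed because 7 racemises.

**2 ⇐ 1; 6 ⇐ 5 ⇐ 4 ⇐ 3.** Two aryl–CHO bonds are cut from 2, leading to 2-methylresorcinol 1, whose two free activated positions are exactly those required. Reagent 6 comes from acid 5 by ligand exchange on iodine, and 5 from orsellinic acid 3 by exhaustive methoxymethylation (4) and cleavage of the ester alone. The protecting group must survive oxidation, a copper Lewis acid, triethylamine and a rhodium carbenoid, and leave under mild acid.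

**13 ⇐ 11 ⇐ 9 + 10; 9 ⇐ 8.** The enol ether of 13 is traced back through dimethyl ketal 12 to enone 11, and the C=C bond of 11 is cut to acetoxyacetaldehyde 9 and the stabilised ylide 10. Aldehyde 9 comes from both halves of cis-1,4-diacetoxybut-2-ene 8 by cleavage of its C=C bond. The forward chain must give the E alkene (stabilised ylide) and the cross-conjugated, less substituted enol ether.

## Roads not taken

**Alternative 1:** The two C–C bonds that complete the orsellinate benzene ring are cut. In the forward direction the C7 but-2-ynoate A2 adds to the bis(silyloxy)diene A3, and the bicyclo[2.2.2]octadiene loses isobutene to give the bis(trimethylsilyl) ether A1, which is hydrolysed to 18 on work-up.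
- Merits: the ester to the tertiary alcohol is made with a small alkynoic acid, not a hindered benzoic acid, and the silyl ethers fall off without an acidic deprotection. The last point is gentler than step 12 of the chosen plan.
- Weak points: it assumes the enantiopure azaphilone alcohol and so leaves the C7 problem entirely to another route. A3 is very electron-rich and the pyranoquinone of A2 offers several acceptor positions besides the ynoate. Expelling isobutene needs prolonged heating, which the allylic acetate and pyranoquinone may not tolerate. It builds a ring that can be bought.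
- Comparison: the chosen plan answers the hindered-ester problem differently, by forming C7–O oxidatively (step 5), and uses orsellinic acid as purchased. Against the milder deprotection of alternative 1 it sets the fact that it addresses the stereocentre at all.

**Alternative 2:** The C7–C8 bond is cut. In the forward direction a chiral triazolylidene carbene converts the aldehyde of the pyran aldehyde–diketone A5 into an acyl-anion equivalent that adds to the C7 ketone, closing the carbocycle and giving the tertiary alcohol A4.
- Merits: intramolecular aldehyde–ketone benzoin cyclisation to a six-membered tertiary ketol is an established enantioselective reaction type. The stereo-determining step is therefore better founded than step 9.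
- Weak points: A5 is a base-sensitive 4-ylidene-4H-pyran that is no easier to make than the core itself. Its aldehyde is a vinylogous formate and a poor partner for the carbene. The diketone offers a second ketone (C6, five-membered closure). A4 must then be acylated at its hindered tertiary hydroxyl with an activated derivative of 5 to reach 17, which is the acyl transfer the chosen plan avoids.
- Comparison: alternative 2 is stronger on precedent for stereocontrol. The chosen plan sets against this a substrate reached in two steps from a bought phenol, an ester already in place before the stereo-defining step, and assembly from three simple blocks.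

**Alternative 3:** The C8a=C4a bond is cut. In the forward direction a chiral amine turns one formyl group of the symmetric dialdehyde A7 into an enamine whose α-carbon attacks the other aldehyde; dehydration gives the mono-formyl quinol ester A6 with C7 set.
- Merits: A6 carries a single formyl group. The pyran annulation with 13 that would follow has no half to confuse, and no formyl group needs removing afterwards. In both respects it is cleaner than the chosen plan, which spends step 10 on deformylation and must guard the pyran against reopening.
- Weak points: A7 has no short preparation. Each of its arms is a chelated β-keto aldehyde enol that gives unreactive vinylogous amides with secondary amines, and its 2-acyloxy-1,3-diketone core invites retro-Claisen cleavage by the catalyst.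
- Comparison: the unsolved part of alternative 3 is its substrate, whereas the unsolved part of the chosen plan is a selectivity. The chosen plan's substrate 7 is simple, and a racemic fallback with late resolution exists.

Key step: step 9

Assumption: C7 of the target is (S) as read from the SMILES; in 14, 15 and 16 the CIP letters change with the substituents, but the spatial arrangement at C7 is the same from 14 to 18.

## Route

Step 1
Reactants: 1 2-methylresorcinol
Product: 2 4,6-dihydroxy-5-methylbenzene-1,3-dicarbaldehyde
Conditions: hexamethylenetetramine (4 equiv), CF3CO2H, reflux; then 3 M HCl, 60 °C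
Reagents that add atoms: hexamethylenetetramine, C1N2CN3CN1CN(C2)C3; water, O
Why: Duff formylation; the two free positions are each ortho to one hydroxyl and para to the other, the methyl group blocks the position between the hydroxyls, and excess reagent in trifluoroacetic acid should drive the second formylation.

Step 2
Reactants: 3 orsellinic acid (2,4-dihydroxy-6-methylbenzoic acid)
Product: 4 methoxymethyl 2,4-bis(methoxymethoxy)-6-methylbenzoate
Conditions: NaH (3.6 equiv), MeOCH2Cl (3.6 equiv), DMF, 0 °C → rt
Reagents that add atoms: chloromethyl methyl ether, COCCl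
Why: Williamson-type O-alkylation of the carboxylate and both phenoxides; the sodium salt in DMF should also alkylate the hydrogen-bonded 2-hydroxyl.

Step 3
Reactants: 4 methoxymethyl 2,4-bis(methoxymethoxy)-6-methylbenzoate
Product: 5 2,4-bis(methoxymethoxy)-6-methylbenzoic acid
Conditions: LiOH·H2O (3 equiv), THF/MeOH/H2O, rt; then 1 M HCl to pH 4, 0 °C
Reagents that add atoms: lithium hydroxide, [Li+].[OH-]
Why: Saponification; the acyloxymethyl ester is cleaved by hydroxide while the aryl methoxymethyl ethers are stable to base, and brief cold acidification to pH 4 leaves them intact.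

Step 4
Reactants: 5 2,4-bis(methoxymethoxy)-6-methylbenzoic acid
Product: 6 phenyliodine bis[2,4-bis(methoxymethoxy)-6-methylbenzoate]
Conditions: PhI(OAc)2 (0.5 equiv), PhCl, 50 °C, 20 mbar (AcOH distilled off)
Reagents that add atoms: (diacetoxyiodo)benzene, CC(=O)OI(OC(C)=O)c1ccccc1
Why: Carboxylate ligand exchange on trivalent iodine, driven by removal of acetic acid; the standard preparation of [bis(acyloxy)iodo]arenes.

Step 5
Reactants: 2 4,6-dihydroxy-5-methylbenzene-1,3-dicarbaldehyde; 6 phenyliodine bis[2,4-bis(methoxymethoxy)-6-methylbenzoate]
Product: 7 3,5-diformyl-2-hydroxy-1-methyl-6-oxocyclohexa-2,4-dien-1-yl 2,4-bis(methoxymethoxy)-6-methylbenzoate (racemic; enantiomers interconvert by tautomerism)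
Conditions: 6 (1.1 equiv), CH2Cl2/(CF3)2CHOH 4:1, −20 → 0 °C
Reagents that add atoms: none
Why: Wessely-type oxidative dearomatising acyloxylation: the phenol exchanges onto iodine and a carboxylate is delivered to the methyl-bearing carbon between the two oxygens, the only oxidisable ring carbon without a formyl group, with loss of iodobenzene. The C7–O bond forms with the carboxylate as nucleophile, so the hindered acyl carbon is never attacked. The new centre needs no control because 7 racemises.

Step 6
Reactants: 8 cis-1,4-diacetoxybut-2-ene
Product: 9 2-oxoethyl acetate (acetoxyacetaldehyde)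
Conditions: O3, CH2Cl2, −78 °C; then Me2S, −78 °C → rt
Reagents that add atoms: ozone, [O-][O+]=O
Why: Ozonolysis with reductive work-up; the symmetric alkene gives two equivalents of one aldehyde, used as a crude solution.

Step 7
Reactants: 9 2-oxoethyl acetate; 10 1-(triphenylphosphoranylidene)propan-2-one
Product: 11 (E)-4-oxopent-2-en-1-yl acetate
Conditions: CH2Cl2, rt
Reagents that add atoms: none
Why: Wittig olefination with a stabilised ylide, which should give the E enone under neutral conditions that spare the acetate.

Step 8
Reactants: 11 (E)-4-oxopent-2-en-1-yl acetate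
Product: 13 (E)-4-methoxypenta-2,4-dien-1-yl acetate, via dimethyl ketal 12 (not isolated)
Conditions: MeOSiMe3 (2.5 equiv), Me3SiOTf (5 mol%), CH2Cl2, −78 °C; then i-Pr2NEt (1.6 equiv), Me3SiOTf (1.2 equiv), −78 → 0 °C
Reagents that add atoms: methoxytrimethylsilane, CO[Si](C)(C)C
Why: Silyl-triflate-catalysed ketalisation with an alkoxysilane converts the enone into its dimethyl ketal without conjugate addition. Silyl triflate with a hindered amine then ionises the ketal and removes a proton from the methyl group, giving the less substituted cross-conjugated enol ether. The E alkene and the acetate are not involved.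

Step 9
Reactants: 7 3,5-diformyl-2-hydroxy-1-methyl-6-oxocyclohexa-2,4-dien-1-yl 2,4-bis(methoxymethoxy)-6-methylbenzoate; 13 (E)-4-methoxypenta-2,4-dien-1-yl acetate
Product: 14 (4aS,7S)-3-[(E)-3-acetoxyprop-1-enyl]-5-formyl-6-hydroxy-3-methoxy-7-methyl-8-oxo-4,4a,7,8-tetrahydro-3H-isochromen-7-yl 2,4-bis(methoxymethoxy)-6-methylbenzoate (C3 epimers; 4a-H cis to the aroyloxy group)
Conditions: Cu(OTf)2 (10 mol%), t-Bu-box [2,2'-(propane-2,2-diyl)bis(4-tert-butyl-4,5-dihydrooxazole)] (11 mol%; enantiomer chosen for the C7 configuration of 14), 2,6-lutidine (1.0 equiv), 13 (2 equiv), 4 Å MS, CH2Cl2, −40 → −20 °C; cold pH 6 phosphate wash, used at once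
Reagents that add atoms: none
Why: Proposed new method: 2,6-lutidine turns racemising 7 into its achiral vinylogous carboxylate, and the divalent-copper complex of the ligand binds one of the two enantiotopic β-oxido-enal units of this anion (the oxygen on C6 and the C5 formyl oxygen) as a six-membered enolate chelate, so that the metal takes the place of the tautomeric proton and the C8a=C4a double bond is fixed in the other half. That free half, O2=C1–C8a=C4a with its formyl group s-cis, adds the electron-rich CH2=C(OMe) bond of 13 in an asynchronous inverse-electron-demand [4+2] cycloaddition with C4–C4a forming ahead of O2–C3; chelation of the reacting formyl group to C8=O is deliberately not the activating mode, because it would hold O2 anti to C4a and out of reach of C3. The closest known reaction types are the divalent-copper bis(oxazoline)-catalysed oxa-Diels–Alder addition of enol ethers to chelating 1-oxadienes and the uncatalysed addition of enol ethers to 2-formyl enones; what is new is that the chiral metal selects a chelation site on a symmetric anion beside the oxadiene instead of binding the oxadiene itself. The pyran ring is closed by the cycloaddition itself (suprafacial on both partners or, at the stepwise limit, 6-exo-trig attack of the free enolate oxygen on the methoxy-stabilised cation while copper holds the oxygens of the other half), and O2 goes to the methoxy-bearing carbon because the nucleophilic CH2 terminus must bond to the β-carbon C4a. C7 is set by site selection: the tert-butyl group flanking the copper-bound C6 oxygen lies beside C7 and is expected on the methyl face, away from the aroyloxy group, which with the chosen ligand enantiomer leaves the C8a-side oxadiene to react and gives (7S). C4a is set by the substrate, the enol ether approaching anti to the aroyloxy group, and C3 is not controlled; both centres are erased in steps 11 and 12, so only the site selection reaches the target. The step also needs the oxadiene mode to win over the 4π mode of 13 and the racemic background to be absent, which the fully substituted C8a and the inertness of the unbound anion should secure. Methanol is left in place at C3 because eliminating it now would pass through ring-opened species whose two formyl-enol halves are equivalent, so 14 is taken into step 10 cold and without storage.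

Step 10
Reactants: 14 (4aS,7S)-3-[(E)-3-acetoxyprop-1-enyl]-5-formyl-6-hydroxy-3-methoxy-7-methyl-8-oxo-4,4a,7,8-tetrahydro-3H-isochromen-7-yl 2,4-bis(methoxymethoxy)-6-methylbenzoate
Product: 15 (4aR,7R)-3-[(E)-3-acetoxyprop-1-enyl]-5-diazo-3-methoxy-7-methyl-6,8-dioxo-4,4a,5,6,7,8-hexahydro-3H-isochromen-7-yl 2,4-bis(methoxymethoxy)-6-methylbenzoate (C3 epimers; same spatial arrangement at C4a and C7 as 14)
Conditions: MeSO2N3 (1.3 equiv), Et3N (2 equiv), MeCN, −20 → 0 °C
Reagents that add atoms: methanesulfonyl azide, CS(=O)(=O)N=[N+]=[N-]
Why: Regitz deformylative diazo transfer: the enolate of the α-formyl ketone adds to the sulfonyl azide and the triazoline fragments with loss of the formyl group as an N-formyl sulfonamide. Triethylamine spares the acetate, the ketal and both esters. Removing the C5 formyl group ends the equivalence of the two halves, so C7 is secure from here on.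

Step 11
Reactants: 15 (4aR,7R)-3-[(E)-3-acetoxyprop-1-enyl]-5-diazo-3-methoxy-7-methyl-6,8-dioxo-4,4a,5,6,7,8-hexahydro-3H-isochromen-7-yl 2,4-bis(methoxymethoxy)-6-methylbenzoate
Product: 16 (7S)-3-[(E)-3-acetoxyprop-1-enyl]-3-methoxy-7-methyl-6,8-dioxo-4,6,7,8-tetrahydro-3H-isochromen-7-yl 2,4-bis(methoxymethoxy)-6-methylbenzoate (C3 epimers)
Conditions: Rh2(OAc)4 (1 mol%), CH2Cl2, 0 °C → rt
Reagents that add atoms: none
Why: Dirhodium carbenoid formation followed by 1,2-hydride shift from C4a, the known conversion of α-diazo ketones with a β-hydrogen into enones; the migrating hydrogen is allylic to the C1=C8a enol ether and should shift readily. The C4a centre is removed and C7 is untouched.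

Step 12
Reactants: 16 (7S)-3-[(E)-3-acetoxyprop-1-enyl]-3-methoxy-7-methyl-6,8-dioxo-4,6,7,8-tetrahydro-3H-isochromen-7-yl 2,4-bis(methoxymethoxy)-6-methylbenzoate
Product: 18 (7S)-3-[(E)-3-acetoxyprop-1-enyl]-7-methyl-6,8-dioxo-7,8-dihydro-6H-isochromen-7-yl 2,4-dihydroxy-6-methylbenzoate (target), via bis(methoxymethyl) ether 17 (not isolated)
Conditions: CF3CO2H/CH2Cl2/H2O 20:80:1, 0 °C
Reagents that add atoms: none
Why: Acid ionises the C3 ketal and loss of a C4 proton, vinylogously α to the dienone, gives the fully conjugated pyranoquinone (E1 elimination of methanol). The same acid cleaves the two aryl methoxymethyl acetals by protonolysis. The quaternary C7 cannot enolise, and the acetate and hindered ester should survive cold acid.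

## Compound list

1 | 2-methylresorcinol | Cc1c(O)cccc1O | starting material
2 | 4,6-dihydroxy-5-methylbenzene-1,3-dicarbaldehyde | Cc1c(O)c(C=O)cc(C=O)c1O | intermediate
3 | orsellinic acid | Cc1cc(O)cc(O)c1C(=O)O | starting material
4 | methoxymethyl 2,4-bis(methoxymethoxy)-6-methylbenzoate | COCOC(=O)c1c(C)cc(OCOC)cc1OCOC | intermediate
5 | 2,4-bis(methoxymethoxy)-6-methylbenzoic acid | Cc1cc(OCOC)cc(OCOC)c1C(=O)O | intermediate
6 | phenyliodine bis[2,4-bis(methoxymethoxy)-6-methylbenzoate] | Cc1cc(OCOC)cc(OCOC)c1C(=O)OI(OC(=O)c1c(C)cc(OCOC)cc1OCOC)c1ccccc1 | intermediate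
7 | 3,5-diformyl-2-hydroxy-1-methyl-6-oxocyclohexa-2,4-dien-1-yl 2,4-bis(methoxymethoxy)-6-methylbenzoate (tautomeric racemate) | O=CC1=CC(C=O)=C(O)C(C)(OC(=O)c2c(C)cc(OCOC)cc2OCOC)C1=O | intermediate
8 | cis-1,4-diacetoxybut-2-ene | CC(=O)OC/C=C\COC(C)=O | starting material
9 | 2-oxoethyl acetate | CC(=O)OCC=O | intermediate
10 | 1-(triphenylphosphoranylidene)propan-2-one | CC(=O)C=P(c1ccccc1)(c1ccccc1)c1ccccc1 | starting material
11 | (E)-4-oxopent-2-en-1-yl acetate | CC(=O)/C=C/COC(C)=O | intermediate
12 | (E)-4,4-dimethoxypent-2-en-1-yl acetate (not isolated) | COC(C)(OC)/C=C/COC(C)=O | intermediate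
13 | (E)-4-methoxypenta-2,4-dien-1-yl acetate | C=C(OC)/C=C/COC(C)=O | intermediate
14 | (4aS,7S)-3-[(E)-3-acetoxyprop-1-enyl]-5-formyl-6-hydroxy-3-methoxy-7-methyl-8-oxo-4,4a,7,8-tetrahydro-3H-isochromen-7-yl 2,4-bis(methoxymethoxy)-6-methylbenzoate (C3 epimers) | CC(=O)OC/C=C/C1(OC)C[C@H]2C(C=O)=C(O)[C@](C)(OC(=O)c3c(C)cc(OCOC)cc3OCOC)C(=O)C2=CO1 | intermediate
15 | (4aR,7R)-3-[(E)-3-acetoxyprop-1-enyl]-5-diazo-3-methoxy-7-methyl-6,8-dioxo-4,4a,5,6,7,8-hexahydro-3H-isochromen-7-yl 2,4-bis(methoxymethoxy)-6-methylbenzoate (C3 epimers) | CC(=O)OC/C=C/C1(OC)C[C@H]2C(=[N+]=[N-])C(=O)[C@](C)(OC(=O)c3c(C)cc(OCOC)cc3OCOC)C(=O)C2=CO1 | intermediate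
16 | (7S)-3-[(E)-3-acetoxyprop-1-enyl]-3-methoxy-7-methyl-6,8-dioxo-4,6,7,8-tetrahydro-3H-isochromen-7-yl 2,4-bis(methoxymethoxy)-6-methylbenzoate (C3 epimers) | CC(=O)OC/C=C/C1(OC)CC2=CC(=O)[C@](C)(OC(=O)c3c(C)cc(OCOC)cc3OCOC)C(=O)C2=CO1 | intermediate
17 | (7S)-3-[(E)-3-acetoxyprop-1-enyl]-7-methyl-6,8-dioxo-7,8-dihydro-6H-isochromen-7-yl 2,4-bis(methoxymethoxy)-6-methylbenzoate (not isolated) | CC(=O)OC/C=C/C1=CC2=CC(=O)[C@](C)(OC(=O)c3c(C)cc(OCOC)cc3OCOC)C(=O)C2=CO1 | intermediate
18 | (7S)-3-[(E)-3-acetoxyprop-1-enyl]-7-methyl-6,8-dioxo-7,8-dihydro-6H-isochromen-7-yl 2,4-dihydroxy-6-methylbenzoate | CC(=O)OC/C=C/C1=CC2=CC(=O)[C@](C)(OC(=O)c3c(C)cc(O)cc3O)C(=O)C2=CO1 | target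

## Step count and risks

Total: 12 steps. Longest linear sequence: 8 steps (3 → 4 → 5 → 6 → 7 → 14 → 15 → 16 → 18).

**Step 9 (key step, proposed new method).**
- What may go wrong:
  - weak discrimination between the two enantiotopic chelation sites, since it rests on one tert-butyl/C7 contact whose sense is a prediction, leading to low enantiomeric purity downstream;
  - loss of side fidelity through heterolysis of the C3–O2 bond of the ketal, or a long-lived zwitterion, followed by reclosure onto the other formyl group;
  - sluggish cycloaddition of the copper-bound anion, or product inhibition of the catalyst;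
  - the diene reacting through its 4π system across C4a=C8a.
- Fallback (known chemistry): set out from 7 and 13 without chiral ligand or base, heating neutral 7 with 13 in toluene over 4 Å sieves (thermal inverse-demand oxa-Diels–Alder addition of an enol ether to a 2-formyl enone). This gives 14 together with the mirror-image ketal F1. The racemate is taken through steps 10 and 11 as 15 with the mirror-image diazo ketone F2, then 16 with the mirror-image enone F3. Compound 16 is separated from F3 by preparative chromatography on a chiral stationary phase, and the route is rejoined at 16.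

**Step 5.**
- What may go wrong: stalled oxidation, because two formyl groups make the phenol electron-poor; or hydrolysis of the aryloxy-iodine intermediate to the free quinol.
- Fallback: set out from 2 and hydroxylate it dearomatively with 2-iodoxybenzoic acid to the free quinol F4. Convert 5 with 1-chloro-N,N,2-trimethylprop-1-en-1-amine into the acid chloride F5, and acylate F4 with F5 (Et3N, 4-dimethylaminopyridine), relying on acyl migration from the enol oxygen to the tertiary oxygen. The route is rejoined at 7.

**Step 8.**
- What may go wrong: deprotonation of the oxocarbenium ion at the acetoxymethylene carbon instead of the methyl group, ionisation of the allylic acetate by the silyl triflate, or hydrolysis of the enol ether on isolation.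
- Fallback: set out from 11 and silylate it (t-BuMe2SiOTf, Et3N) to the silyloxydiene F6. Use F6 in step 9 in place of 13 to give the silyl ketal F7. Steps 10 and 11 then give the diazo ketone F8 and the enone F9, and the acid of step 12 expels the silanol instead of methanol. The route is rejoined at 17.

**Steps 10 and 11 (taken together).**
- What may go wrong: slow diazo transfer at the hindered C5 enolate, which gives 14 time to ring-open and scramble; or diversion of the carbenoid into oxonium ylide formation with the C3 methoxy oxygen instead of hydride shift.
- Fallback: set out from 14 and brominate the enol at C5 (N-bromosuccinimide, pyridine, −40 °C) to the bromo formyl ketone F10. This non-enolisable compound loses its formyl group in methanol/NaHCO3 to give the bromo ketone F11. Dehydrobromination with 1,8-diazabicyclo[5.4.0]undec-7-ene then rejoins the route at 16.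

**Step 12.**
- What may go wrong: alkylation of the liberated resorcinol ring by methoxymethyl cations, or acid-promoted ionisation of the allylic acetate.
- Fallback: set out from 16 and eliminate methanol with pyridinium p-toluenesulfonate, isolating 17. Convert its aryl methoxymethyl ethers without protic acid (Et3SiOTf, 2,2'-bipyridyl) into the bis(triethylsilyl) ether F12, and remove the silyl groups with HF·pyridine. The route is rejoined at 18.

## Further compounds

F1 | step 9 | enantiomer of 14 (C3 epimers) | CC(=O)OC/C=C/C1(OC)C[C@@H]2C(C=O)=C(O)[C@@](C)(OC(=O)c3c(C)cc(OCOC)cc3OCOC)C(=O)C2=CO1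
F2 | step 9 | enantiomer of 15 (C3 epimers) | CC(=O)OC/C=C/C1(OC)C[C@@H]2C(=[N+]=[N-])C(=O)[C@@](C)(OC(=O)c3c(C)cc(OCOC)cc3OCOC)C(=O)C2=CO1
F3 | step 9 | enantiomer of 16 (C3 epimers) | CC(=O)OC/C=C/C1(OC)CC2=CC(=O)[C@@](C)(OC(=O)c3c(C)cc(OCOC)cc3OCOC)C(=O)C2=CO1
F4 | step 5 | 4,5-dihydroxy-5-methyl-6-oxocyclohexa-1,3-diene-1,3-dicarbaldehyde (tautomeric racemate) | O=CC1=CC(C=O)=C(O)C(C)(O)C1=O
F5 | step 5 | 2,4-bis(methoxymethoxy)-6-methylbenzoyl chloride | Cc1cc(OCOC)cc(OCOC)c1C(Cl)=O
F6 | step 8 | (E)-4-(tert-butyldimethylsilyloxy)penta-2,4-dien-1-yl acetate | C=C(O[Si](C)(C)C(C)(C)C)/C=C/COC(C)=O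
F7 | step 8 | analogue of 14 with tert-butyldimethylsilyloxy in place of methoxy at C3 (configuration at C4a and C7 as in 14; C3 epimers) | CC(=O)OC/C=C/C1(O[Si](C)(C)C(C)(C)C)C[C@H]2C(C=O)=C(O)[C@](C)(OC(=O)c3c(C)cc(OCOC)cc3OCOC)C(=O)C2=CO1
F8 | step 8 | analogue of 15 with tert-butyldimethylsilyloxy in place of methoxy at C3 (configuration at C4a and C7 as in 15; C3 epimers) | CC(=O)OC/C=C/C1(O[Si](C)(C)C(C)(C)C)C[C@H]2C(=[N+]=[N-])C(=O)[C@](C)(OC(=O)c3c(C)cc(OCOC)cc3OCOC)C(=O)C2=CO1
F9 | step 8 | analogue of 16 with tert-butyldimethylsilyloxy in place of methoxy at C3 (configuration at C7 as in 16; C3 epimers) | CC(=O)OC/C=C/C1(O[Si](C)(C)C(C)(C)C)CC2=CC(=O)[C@](C)(OC(=O)c3c(C)cc(OCOC)cc3OCOC)C(=O)C2=CO1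
F10 | step 10 | 5-bromo-5-formyl-6,8-dioxo analogue of 14 (configuration at C4a and C7 as in 14; C3 and C5 epimers; not isolated) | CC(=O)OC/C=C/C1(OC)C[C@H]2C(Br)(C=O)C(=O)[C@](C)(OC(=O)c3c(C)cc(OCOC)cc3OCOC)C(=O)C2=CO1
F11 | step 10 | 5-bromo-6,8-dioxo analogue of 15 with bromine and hydrogen in place of the diazo group (configuration at C4a and C7 as in 14; C3 and C5 epimers) | CC(=O)OC/C=C/C1(OC)C[C@H]2C(Br)C(=O)[C@](C)(OC(=O)c3c(C)cc(OCOC)cc3OCOC)C(=O)C2=CO1
F12 | step 12 | (7S)-3-[(E)-3-acetoxyprop-1-enyl]-7-methyl-6,8-dioxo-7,8-dihydro-6H-isochromen-7-yl 6-methyl-2,4-bis(triethylsilyloxy)benzoate | CC(=O)OC/C=C/C1=CC2=CC(=O)[C@](C)(OC(=O)c3c(C)cc(O[Si](CC)(CC)CC)cc3O[Si](CC)(CC)CC)C(=O)C2=CO1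
A1 | alternative 1 | (7S)-3-[(E)-3-acetoxyprop-1-enyl]-7-methyl-6,8-dioxo-7,8-dihydro-6H-isochromen-7-yl 6-methyl-2,4-bis(trimethylsilyloxy)benzoate | CC(=O)OC/C=C/C1=CC2=CC(=O)[C@](C)(OC(=O)c3c(C)cc(O[Si](C)(C)C)cc3O[Si](C)(C)C)C(=O)C2=CO1
A2 | alternative 1 | (7S)-3-[(E)-3-acetoxyprop-1-enyl]-7-methyl-6,8-dioxo-7,8-dihydro-6H-isochromen-7-yl but-2-ynoate | CC(=O)OC/C=C/C1=CC2=CC(=O)[C@](C)(OC(=O)C#CC)C(=O)C2=CO1
A3 | alternative 1 | 1,3-bis(trimethylsilyloxy)-5,5-dimethylcyclohexa-1,3-diene | C[Si](C)(C)OC1=CC(O[Si](C)(C)C)=CC(C)(C)C1
A4 | alternative 2 | (E)-3-[(7S)-7-hydroxy-7-methyl-6,8-dioxo-7,8-dihydro-6H-isochromen-3-yl]prop-2-enyl acetate | CC(=O)OC/C=C/C1=CC2=CC(=O)[C@](C)(O)C(=O)C2=CO1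
A5 | alternative 2 | (E)-3-{4-[(Z)-2,3-dioxobutylidene]-5-formyl-4H-pyran-2-yl}prop-2-enyl acetate | CC(=O)OC/C=C/C1=C/C(=C/C(=O)C(C)=O)C(C=O)=CO1
A6 | alternative 3 | 5-formyl-2-hydroxy-1-methyl-6-oxocyclohexa-2,4-dien-1-yl 2,4-bis(methoxymethoxy)-6-methylbenzoate (configuration at the quaternary carbon as in 18) | O=CC1=CC=C(O)[C@](C)(OC(=O)c2c(C)cc(OCOC)cc2OCOC)C1=O
A7 | alternative 3 | 4-methyl-1,3,5,7-tetraoxoheptan-4-yl 2,4-bis(methoxymethoxy)-6-methylbenzoate | O=CCC(=O)C(C)(OC(=O)c1c(C)cc(OCOC)cc1OCOC)C(=O)CC=O
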